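## Structural features

The target is an open-chain tetraester built around one benzene ring and has no other ring. Read from the neutral end, an (R)-3,4-dihydroxybutanoyl cap acylates the hydroxyl of an (R)-3-hydroxybutanoyl unit. The carbonyl of that unit is bound to the oxygen of the R-configured carbinol carbon CH(CH3)CH2Ar of a 2-oxypropyl chain at C6 of a 2,4-dihydroxybenzoate, and the C1 carboxyl of the ring is esterified by the hydroxyl of (S)-3-hydroxybutanoic acid, which ends in the free acid. The four stereocentres (R in the cap, R in the internal unit, R at the side-chain carbinol, S in the terminal unit) are separated from one another by three or more atoms, so none can steer another and each must be set on its own. All three aliphatic ester links carry an oxygen β to the carbonyl and can be lost by E1cB elimination, the 1,2-diol of the cap can lactonise onto its own ester carbonyl and expel the rest of the chain, and the benzoate carbonyl is shielded by two ortho substituents. The most delicate region is the C6 side chain: a free hydroxyl on CH(CH3)CH2Ar lies within reach of the C1 ester carbonyl and would close a six-membered isochromanone lactone, so this oxygen should never be free while an ester sits on C1. The real difficulty is therefore to create the ester between the internal carbonyl and the side-chain carbinol with R configuration without passing through that alcohol, and to join the hindered C1 carboxyl to a secondary alcohol with S configuration. The key step exploits the sequence C(=O)–O–CH(CH3)–CH2–Ar: without the bridging oxygen it is an α-methyl-β-aryl ketone, C(=O)–CH(CH3)–CH2–Ar, whose stereocentre can be set by enolate benzylation and into which a peracid reinserts the oxygen with retention.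

## Logic of the disconnections

28 from 27. The five benzylic C–O bonds (two phenol ethers, the two cap ethers and the terminal ester) are cut in one operation. Every hydroxyl and the acid thus stay masked until nothing else has to be done, which keeps lactonisation and acyl migration out of all earlier steps. The forward step must be a neutral reductive cleavage that spares three β-oxygenated esters.

27 from 23 and 25. The alkyl–oxygen bond O–CH(CH3) of the terminal benzoate ester is cut, not the acyl–oxygen bond. The carbonyl of 23 is flanked by two ortho substituents and resists attack, whereas its carboxylate oxygen can act as a nucleophile; the cut also lets the S centre arise by inversion from the R-configured 25. The forward step must be an SN2 displacement at a β-hydroxy ester without elimination, and 23 must carry no other free hydroxyl.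

23 from 22. Only the tert-butyl–oxygen bond is cut. The tert-butyl ester keeps the C1 carboxyl inert and the ring less electron-rich through the organometallic steps and the oxidation. It must leave under acid that spares benzyl ethers and aliphatic esters.

22 from 20 (key disconnection). The bridging oxygen between the internal carbonyl and the side-chain carbinol carbon is deleted: the C(=O)–O and O–CH bonds are cut and a C(=O)–CH bond takes their place. The ester and its R carbinol become an all-carbon α-methyl ketone, so the stereocentre turns into an enolate-alkylation problem and the hydroxyl that would lactonise never exists as such. The forward step must insert oxygen on the branched side of the ketone with retention, without oxidising the ring or eliminating the β-acyloxy group.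

20 from 14 and 19. The acyl–oxygen bond of the cap ester is cut, giving a secondary alcohol and a protected acid. Attaching the cap before the oxygen insertion makes the CH2 side of the ketone a poorer migrating group and saves late steps. The acylation must not trigger β-elimination in a β-hydroxy ketone.

14 from 10 and 11. The C4–C5 bond of the hexyl chain is cut in the aldol sense, which reduces the chain to a methyl ketone and a two-carbon aldehyde. The forward step needs enolisation on the methyl side only and reagent control of the new carbinol, because the α-methyl centre is too weak a control element.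

10 from 9, and 9 from 8. The acyl–CH3 bond and then the acyl–S and acyl–N bonds are cut, which traces the methyl ketone back to the auxiliary-bound acyl group. The forward steps must be acyl substitutions that stop at the ketone and do not epimerise the α-centre.

8 from 7, 7 from 6, 6 from 4. The O–C(CH3)3 bond, the oxidation level of the carboxyl and finally the ring C–CHO bond are removed, leaving a ring with two benzyloxy groups and the side chain. This requires electrophilic substitution at the ring carbon ortho to the side chain and esterification of a hindered acid through its oxygen.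

4 from 1 and 2. The Cα–CH2Ar bond is cut. This gives two commercial compounds and places the only stereocentre of the fragment under auxiliary control. The forward step must be a face-selective alkylation of a chelated enolate.

19 from 17, 17 from 16, 16 from 15. The two benzyl ether bonds and the C–H bonds of the primary carbinol are traced back to a hydroxy diester of the chiral pool. This requires reduction of only the ester next to the hydroxyl, and benzylation without alkoxide formation.

25 from 24. The benzyl–oxygen bond of the ester is cut, which asks only for O-alkylation of a carboxylate.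

## Other disconnections considered

Alternative 1: The cut goes through the benzene ring at C1–C2 and C5–C6.
- Cut and forward step: ring carbons C1 and C6 come from the triple bond of ynoate A2, an (R)-5-acyloxyhex-2-ynoate that already carries the internal unit, the dibenzyl cap and the S-configured terminal benzyl ester. C2–C5 come from the bis(silyloxy)diene A3. A2 and A3 would be heated together; the CH2 terminus of A3 bonds to the alkyne carbon bearing the side chain and the ketene-acetal terminus to the carbon bearing the ester. Loss of methanol and of the silyl groups aromatises the adduct to the free resorcinol A1, which one hydrogenolysis would convert into the target.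
- In its favour: the hindered benzoate is made as an unhindered ynoate ester, the phenols never need protection, the side-chain carbinol can come from a chiral-pool homopropargylic alcohol without auxiliary or oxidation, and the plan is highly convergent.
- Against it here: a β-alkyl ynoate is a weak dienophile for this diene and needs strong heating, which three β-oxygenated esters must survive. The propargylic CH2 of A2 lies between the triple bond and a carbon bearing an acyloxy group, so isomerisation to the allenoate or elimination to an enyne threatens. Open-chain Michael addition can compete with ring closure. All of this happens on the fully assembled chain, where a failure costs most.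
- Comparison: on structure the two plans are equal, since both bring the side-chain oxygen in already acylated. On mechanism the regiochemistry of the cycloaddition is as predictable as the migration preference in step 12, but the chosen plan transfers its stereocentre by a concerted shift under mild buffered conditions, whereas the alternative depends on a thermal tolerance that is hard to foresee. On step economy and on freedom from phenol protecting groups the alternative is the better plan; the chosen plan is better in the reliability of each single step.

Alternative 2: The cut removes the acyl–oxygen bond of the benzoate ester and the ring bond C1–C6.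
- Cut and forward step: heating diketo-dioxinone A5 would release an acylketene, which the S-configured hydroxy ester A6 traps as a triketo ester. Cs2CO3 and then acid close C1–C6 by aldol condensation and dehydration to the resorcylate A4.
- In its favour: the ester of the hindered carboxyl is formed by addition of the alcohol to a ketene, which is insensitive to the later ortho substituents and proceeds with retention. A6 is therefore used in its final configuration and no inverting esterification is needed; on this point the alternative is the better plan. The phenols appear free, and the carbinol comes from a chiral-pool silyloxybutanoate.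
- Against it here: A4 still lacks the internal unit and the cap and carries the side-chain oxygen as a silyl ether. Removing the silyl group frees exactly the hydroxyl that can lactonise onto the benzoate and expel the terminal unit. The following acylation must then distinguish this secondary alcohol from two free phenols, or the phenols must be protected after all. The polyketone A5 needs several enolate acylations and exists as a tautomeric mixture.
- Comparison: on structure the chosen plan is better, because its side-chain oxygen is born acylated, while the alternative must unmask it next to the ester. On mechanism the two are equal in stereochemical safety (chiral pool against auxiliary plus retentive migration). On step economy the ring construction of the alternative is shorter, but desilylation, selective acylation and final deprotection bring the totals close, so the two are about equal.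

Alternative 3: The cut removes the cap C1–C2 bond and the cap acyl–oxygen bond.
- Cut and forward step: the cap is assembled from carbon monoxide, the (R)-glycidyl ether A9 and the free hydroxyl of the cap-less triester A8. With Co2(CO)8 and 3-hydroxypyridine under CO pressure the epoxide would be opened at its terminal carbon, CO inserted, and the acylcobalt intercepted by A8 to give A7. Hydrogenolysis of its four benzyl groups would follow.
- In its favour: the cap skeleton and its ester are made in one step from a commercial enantiopure epoxide, and the stereocentre is not touched, which is as safe as the chiral-pool source of 19. The three-step preparation of 19 and one benzyl group are saved, so for the cap the alternative is the better plan in step economy.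
- Against it here: this carbonylation is normally run with a simple alcohol in large excess, whereas A8 is a precious secondary β-hydroxy ester that would be the limiting partner. The nucleophilic co-catalyst and the cobalt alkoxides can transesterify or eliminate the β-acyloxy esters already present. The free β-hydroxyl of A7 invites acyl migration. The step also addresses only the easiest bond of the molecule: A8 still requires the side-chain ester and the hindered benzoate.
- Comparison: structurally the alternative complements the chosen plan and does not replace it. Mechanistically the two ways of attaching the cap are equally safe for configuration. The alternative is shorter by about two steps but places an uncertain three-component reaction on the most advanced intermediate, where the chosen plan uses a routine acylation.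

Key step: step 12

Assumption: the enolborinate formed from a methyl ketone and (+)-Ipc2BCl is taken to add to the si face of an aldehyde, which for 11 gives the R carbinol; the sense is to be confirmed on 14 (for example through its Mosher esters), and the enantiomeric reagent would be used if it proved opposite.

## Route

Step 1
Reactants: 1 (S)-4-benzyl-3-propionyloxazolidin-2-one; 2 3,5-bis(benzyloxy)benzyl bromide
Product: 4 (S)-4-benzyl-3-{(R)-3-[3,5-bis(benzyloxy)phenyl]-2-methylpropanoyl}oxazolidin-2-one, via sodium Z-enolate 3 (not isolated)
Conditions: NaN(SiMe3)2, THF, −78 °C; then 2, −78 → −40 °C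
Reagents that add atoms: none
Why: Evans asymmetric alkylation: the base gives the chelated Z enolate 3, one face of which is shielded by the C4 benzyl group of the auxiliary, so the reactive benzylic bromide enters from the other face and sets the R configuration at the new α-methyl centre.

Step 2
Reactants: 4 (S)-4-benzyl-3-{(R)-3-[3,5-bis(benzyloxy)phenyl]-2-methylpropanoyl}oxazolidin-2-one
Product: 6 (S)-4-benzyl-3-{(R)-3-[3,5-bis(benzyloxy)-2-formylphenyl]-2-methylpropanoyl}oxazolidin-2-one, via aryl iminium chloride 5 (not isolated)
Conditions: POCl3, DMF, 0 °C → rt; then aq. NaOAc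
Reagents that add atoms: N,N-dimethylformamide, CN(C)C=O; water, O
Why: Vilsmeier–Haack formylation: the chloroiminium ion substitutes the resorcinol diether ring at the carbon ortho to the side chain and para to a benzyloxy group (the doubly flanked carbon between the two benzyloxy groups reacts more slowly), and aqueous acetate hydrolyses iminium 5 to the aldehyde. The imide offers no nucleophilic site and the α-centre is not enolised.

Step 3
Reactants: 6 (S)-4-benzyl-3-{(R)-3-[3,5-bis(benzyloxy)-2-formylphenyl]-2-methylpropanoyl}oxazolidin-2-one
Product: 7 2,4-bis(benzyloxy)-6-{(R)-3-[(S)-4-benzyl-2-oxooxazolidin-3-yl]-2-methyl-3-oxopropyl}benzoic acid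
Conditions: NaClO2, NaH2PO4, 2-methyl-2-butene, t-BuOH/THF/H2O, 0 °C → rt
Reagents that add atoms: sodium chlorite, [Na+].[O-]Cl=O
Why: Pinnick oxidation: chlorous acid converts the aryl aldehyde into the acid while 2-methyl-2-butene traps the hypochlorous acid that would otherwise chlorinate the electron-rich ring; imide, ethers and the α-centre are inert.

Step 4
Reactants: 7 2,4-bis(benzyloxy)-6-{(R)-3-[(S)-4-benzyl-2-oxooxazolidin-3-yl]-2-methyl-3-oxopropyl}benzoic acid
Product: 8 tert-butyl 2,4-bis(benzyloxy)-6-{(R)-3-[(S)-4-benzyl-2-oxooxazolidin-3-yl]-2-methyl-3-oxopropyl}benzoate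
Conditions: Cl3CC(=NH)Ot-Bu, CH2Cl2/cyclohexane, rt
Reagents that add atoms: tert-butyl 2,2,2-trichloroacetimidate, CC(C)(C)OC(=N)C(Cl)(Cl)Cl
Why: Esterification by alkyl–oxygen bond formation: the acid protonates the imidate and the carboxylate captures the tert-butyl cation, so the carbonyl shielded by two ortho substituents is never attacked.

Step 5
Reactants: 8 tert-butyl 2,4-bis(benzyloxy)-6-{(R)-3-[(S)-4-benzyl-2-oxooxazolidin-3-yl]-2-methyl-3-oxopropyl}benzoate
Product: 9 tert-butyl 2,4-bis(benzyloxy)-6-[(R)-3-(ethylsulfanyl)-2-methyl-3-oxopropyl]benzoate
Conditions: EtSH, n-BuLi, THF, 0 °C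
Reagents that add atoms: ethanethiol, CCS
Why: Thiolate cleavage of an Evans imide: the soft, weakly basic lithium ethanethiolate attacks the exocyclic carbonyl selectively, also in α-branched imides, and releases the auxiliary without epimerisation; the hindered tert-butyl benzoate does not react.

Step 6
Reactants: 9 tert-butyl 2,4-bis(benzyloxy)-6-[(R)-3-(ethylsulfanyl)-2-methyl-3-oxopropyl]benzoate
Product: 10 tert-butyl 2,4-bis(benzyloxy)-6-[(R)-2-methyl-3-oxobutyl]benzoate
Conditions: Me2CuLi (MeLi, CuI), Et2O, −78 → −40 °C
Reagents that add atoms: lithium dimethylcuprate, [Li+].C[Cu-]C (made in the flask from methyllithium, [Li]C, and CuI)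
Why: Ketone synthesis from a thioester and a lithium dialkylcuprate: Me2CuLi replaces the thiolate by methyl and adds neither to the ketone formed nor to the tert-butyl ester; the non-basic reagent leaves the α-centre untouched.

Step 7
Reactants: 10 tert-butyl 2,4-bis(benzyloxy)-6-[(R)-2-methyl-3-oxobutyl]benzoate; 11 acetaldehyde
Product: 14 tert-butyl 2,4-bis(benzyloxy)-6-[(2R,5R)-5-hydroxy-2-methyl-3-oxohexyl]benzoate, via boron enolate 12 (not isolated), via boron aldolate 13 (not isolated)
Conditions: (+)-Ipc2BCl, Et3N, Et2O, 0 °C; then 11, −78 → −20 °C; then H2O2, MeOH, pH 7 buffer, 0 °C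
Reagents that add atoms: none
Why: Paterson boron aldol reaction: Ipc2BCl and Et3N enolise the methyl side of 10 to enolborinate 12, which adds to 11 through a cyclic transition state in which the isopinocampheyl ligands select the si face of the aldehyde, giving aldolate 13 and, after oxidative work-up, the R carbinol (reagent control). The branched α-carbon is not enolised, so its configuration is kept, and any C5 epimer is removed by chromatography.

Step 8
Reactants: 15 dimethyl (R)-malate
Product: 16 methyl (R)-3,4-dihydroxybutanoate
Conditions: BH3·SMe2, NaBH4 (5 mol %), THF, 0 °C → rt; then MeOH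
Reagents that add atoms: none
Why: Hydroxyl-directed chemoselective reduction: the free hydroxyl binds borane and hydride is delivered, with NaBH4 as catalyst, through a five-membered chelate to the adjacent ester only; the stereocentre is not involved. The diol ester is used at once because it lactonises on standing.

Step 9
Reactants: 16 methyl (R)-3,4-dihydroxybutanoate
Product: 17 methyl (R)-3,4-bis(benzyloxy)butanoate
Conditions: Cl3CC(=NH)OBn, TfOH (cat.), CH2Cl2/cyclohexane, 0 °C → rt
Reagents that add atoms: benzyl 2,2,2-trichloroacetimidate, N=C(OCc1ccccc1)C(Cl)(Cl)Cl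
Why: Acid-catalysed O-benzylation with the trichloroacetimidate: no alkoxide is formed, so the β-hydroxy ester cannot undergo retro-aldol cleavage or elimination, and both hydroxyls are etherified.

Step 10
Reactants: 17 methyl (R)-3,4-bis(benzyloxy)butanoate
Product: 19 (R)-3,4-bis(benzyloxy)butanoic acid, via lithium carboxylate 18 (not isolated)
Conditions: LiOH, THF/H2O, 0 °C; then 1 M HCl
Reagents that add atoms: lithium hydroxide, [Li+].[OH-]
Why: Saponification of the methyl ester at low temperature to carboxylate 18, then acidification; the mild hydroxide conditions limit β-elimination of the benzyloxy group.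

Step 11
Reactants: 14 tert-butyl 2,4-bis(benzyloxy)-6-[(2R,5R)-5-hydroxy-2-methyl-3-oxohexyl]benzoate; 19 (R)-3,4-bis(benzyloxy)butanoic acid
Product: 20 tert-butyl 2,4-bis(benzyloxy)-6-[(2R,5R)-5-{[(R)-3,4-bis(benzyloxy)butanoyl]oxy}-2-methyl-3-oxohexyl]benzoate
Conditions: EDC·HCl, DMAP (cat.), CH2Cl2, 0 °C
Reagents that add atoms: none
Why: Steglich-type carbodiimide esterification of the secondary hydroxyl with DMAP as acyl-transfer catalyst; the low temperature and the catalytic amount of base limit E1cB loss of the new β-acyloxy group from the ketone and of benzyl alcohol from the activated acid, and no stereocentre is touched.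

Step 12
Reactants: 20 tert-butyl 2,4-bis(benzyloxy)-6-[(2R,5R)-5-{[(R)-3,4-bis(benzyloxy)butanoyl]oxy}-2-methyl-3-oxohexyl]benzoate
Product: 22 tert-butyl 2,4-bis(benzyloxy)-6-[(R)-2-{[(R)-3-{[(R)-3,4-bis(benzyloxy)butanoyl]oxy}butanoyl]oxy}propyl]benzoate, via Criegee adduct 21 (not isolated)
Conditions: (CF3CO)2O, urea·H2O2, Na2HPO4, CH2Cl2, 0 °C
Reagents that add atoms: trifluoroperacetic acid, OOC(=O)C(F)(F)F (made in the flask from trifluoroacetic anhydride and urea–hydrogen peroxide)
Why: Baeyer–Villiger oxidation: trifluoroperacetic acid adds to the ketone carbonyl of 20 to give the Criegee adduct 21, and the group that lies antiperiplanar to the O–O bond and best carries positive charge shifts from carbon to oxygen as trifluoroacetate leaves. The closest known reaction type is the peracid oxidation of acyclic α-branched ketones to esters of secondary alcohols, which proceeds with retention at the migrating carbon. No ring is closed. The one stereocentre that the step creates, the R carbinol carbon O–CH(CH3)CH2Ar, is controlled by the configuration of the α-methyl carbon set in step 1, because the 1,2-shift is concerted and suprafacial. Regioselectivity is needed between the secondary carbon and the CH2 group, and both the higher substitution of the former and the electron-withdrawing β-acyloxy group on the latter favour the wanted migration. Chemoselectivity is needed against oxidation of the dialkoxybenzene ring; the ring ester lowers its electron density, and the low temperature, the small excess of peracid and the phosphate buffer are chosen to keep the insertion ahead of ring hydroxylation. The buffer also takes up the trifluoroacetic acid that would otherwise cleave the tert-butyl ester or promote enolisation and loss of the β-acyloxy group. Because the side-chain oxygen is created already acylated, it cannot close the six-membered lactone onto the neighbouring benzoate.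

Step 13
Reactants: 22 tert-butyl 2,4-bis(benzyloxy)-6-[(R)-2-{[(R)-3-{[(R)-3,4-bis(benzyloxy)butanoyl]oxy}butanoyl]oxy}propyl]benzoate
Product: 23 2,4-bis(benzyloxy)-6-[(R)-2-{[(R)-3-{[(R)-3,4-bis(benzyloxy)butanoyl]oxy}butanoyl]oxy}propyl]benzoic acid
Conditions: CF3CO2H/CH2Cl2 (1:4), 0 °C → rt
Reagents that add atoms: none
Why: Acidolysis of the tert-butyl ester by alkyl–oxygen cleavage to isobutene, which does not depend on access to the hindered carbonyl; the aliphatic esters and the benzyl ethers tolerate brief exposure to dilute anhydrous acid, and the acylated side-chain oxygen cannot lactonise onto the freed acid.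

Step 14
Reactants: 24 sodium (R)-3-hydroxybutanoate
Product: 25 benzyl (R)-3-hydroxybutanoate
Conditions: BnBr, DMF, rt
Reagents that add atoms: benzyl bromide, BrCc1ccccc1
Why: SN2 O-alkylation of the carboxylate by benzyl bromide; the secondary hydroxyl is not ionised under these conditions and the stereocentre is not involved.

Step 15
Reactants: 23 2,4-bis(benzyloxy)-6-[(R)-2-{[(R)-3-{[(R)-3,4-bis(benzyloxy)butanoyl]oxy}butanoyl]oxy}propyl]benzoic acid; 25 benzyl (R)-3-hydroxybutanoate
Product: 27 (S)-4-(benzyloxy)-4-oxobutan-2-yl 2,4-bis(benzyloxy)-6-[(R)-2-{[(R)-3-{[(R)-3,4-bis(benzyloxy)butanoyl]oxy}butanoyl]oxy}propyl]benzoate, via alkoxyphosphonium carboxylate 26 (not isolated)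
Conditions: PPh3, DIAD, THF, 0 °C → rt
Reagents that add atoms: none
Why: Mitsunobu esterification: PPh3 and DIAD convert 25 into the alkoxyphosphonium ion of ion pair 26, and the carboxylate oxygen displaces phosphine oxide by SN2 with inversion, turning the R carbinol into the S ester. The acid reacts as an oxygen nucleophile, so the hindrance at its carbonyl is irrelevant, and 23 has no other free hydroxyl.

Step 16
Reactants: 27 pentabenzyl derivative of the target
Product: 28 target
Conditions: H2 (1 atm), 10% Pd/C, EtOAc, rt
Reagents that add atoms: none
Why: Hydrogenolysis of the five benzylic C–O bonds (two aryl ethers, two alkyl ethers, one ester) over palladium under neutral conditions, which leave the ester links and all four stereocentres untouched; filtration and evaporation without heat or acid limit lactonisation of the freed dihydroxybutanoyl end.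

## Compound list

1 | (S)-4-benzyl-3-propionyloxazolidin-2-one | CCC(=O)N1[C@@H](Cc2ccccc2)COC1=O | starting material
2 | 3,5-bis(benzyloxy)benzyl bromide | BrCc1cc(OCc2ccccc2)cc(OCc2ccccc2)c1 | starting material
3 | sodium Z-enolate of 1 | C/C=C(\[O-])N1[C@@H](Cc2ccccc2)COC1=O.[Na+] | intermediate (not isolated)
4 | (S)-4-benzyl-3-{(R)-3-[3,5-bis(benzyloxy)phenyl]-2-methylpropanoyl}oxazolidin-2-one | C[C@H](Cc1cc(OCc2ccccc2)cc(OCc2ccccc2)c1)C(=O)N1[C@@H](Cc2ccccc2)COC1=O | intermediate
5 | aryl dimethyliminium chloride formed from 4 at the ring carbon ortho to the side chain | C[C@H](Cc1cc(OCc2ccccc2)cc(OCc2ccccc2)c1C=[N+](C)C)C(=O)N1[C@@H](Cc2ccccc2)COC1=O.[Cl-] | intermediate (not isolated)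
6 | (S)-4-benzyl-3-{(R)-3-[3,5-bis(benzyloxy)-2-formylphenyl]-2-methylpropanoyl}oxazolidin-2-one | C[C@H](Cc1cc(OCc2ccccc2)cc(OCc2ccccc2)c1C=O)C(=O)N1[C@@H](Cc2ccccc2)COC1=O | intermediate
7 | 2,4-bis(benzyloxy)-6-{(R)-3-[(S)-4-benzyl-2-oxooxazolidin-3-yl]-2-methyl-3-oxopropyl}benzoic acid | C[C@H](Cc1cc(OCc2ccccc2)cc(OCc2ccccc2)c1C(=O)O)C(=O)N1[C@@H](Cc2ccccc2)COC1=O | intermediate
8 | tert-butyl 2,4-bis(benzyloxy)-6-{(R)-3-[(S)-4-benzyl-2-oxooxazolidin-3-yl]-2-methyl-3-oxopropyl}benzoate | C[C@H](Cc1cc(OCc2ccccc2)cc(OCc2ccccc2)c1C(=O)OC(C)(C)C)C(=O)N1[C@@H](Cc2ccccc2)COC1=O | intermediate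
9 | tert-butyl 2,4-bis(benzyloxy)-6-[(R)-3-(ethylsulfanyl)-2-methyl-3-oxopropyl]benzoate | CCSC(=O)[C@H](C)Cc1cc(OCc2ccccc2)cc(OCc2ccccc2)c1C(=O)OC(C)(C)C | intermediate
10 | tert-butyl 2,4-bis(benzyloxy)-6-[(R)-2-methyl-3-oxobutyl]benzoate | CC(=O)[C@H](C)Cc1cc(OCc2ccccc2)cc(OCc2ccccc2)c1C(=O)OC(C)(C)C | intermediate
11 | acetaldehyde | CC=O | starting material
12 | bis[(1S,2R,3S,5S)-isopinocampheyl]boron enolate of 10 | C=C(OB([C@H]1C[C@H]2C[C@@H]([C@@H]1C)C2(C)C)[C@H]1C[C@H]2C[C@@H]([C@@H]1C)C2(C)C)[C@H](C)Cc1cc(OCc2ccccc2)cc(OCc2ccccc2)c1C(=O)OC(C)(C)C | intermediate (not isolated)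
13 | bis[(1S,2R,3S,5S)-isopinocampheyl]boron aldolate of 14 | C[C@H](CC(=O)[C@H](C)Cc1cc(OCc2ccccc2)cc(OCc2ccccc2)c1C(=O)OC(C)(C)C)OB([C@H]1C[C@H]2C[C@@H]([C@@H]1C)C2(C)C)[C@H]1C[C@H]2C[C@@H]([C@@H]1C)C2(C)C | intermediate (not isolated)
14 | tert-butyl 2,4-bis(benzyloxy)-6-[(2R,5R)-5-hydroxy-2-methyl-3-oxohexyl]benzoate | C[C@H](CC(=O)[C@H](C)Cc1cc(OCc2ccccc2)cc(OCc2ccccc2)c1C(=O)OC(C)(C)C)O | intermediate
15 | dimethyl (R)-malate (dimethyl D-malate) | COC(=O)C[C@@H](O)C(=O)OC | starting material
16 | methyl (R)-3,4-dihydroxybutanoate | COC(=O)C[C@@H](O)CO | intermediate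
17 | methyl (R)-3,4-bis(benzyloxy)butanoate | COC(=O)C[C@@H](OCc1ccccc1)COCc1ccccc1 | intermediate
18 | lithium (R)-3,4-bis(benzyloxy)butanoate | [Li+].[O-]C(=O)C[C@@H](OCc1ccccc1)COCc1ccccc1 | intermediate (not isolated)
19 | (R)-3,4-bis(benzyloxy)butanoic acid | OC(=O)C[C@@H](OCc1ccccc1)COCc1ccccc1 | intermediate
20 | tert-butyl 2,4-bis(benzyloxy)-6-[(2R,5R)-5-{[(R)-3,4-bis(benzyloxy)butanoyl]oxy}-2-methyl-3-oxohexyl]benzoate | C[C@H](CC(=O)[C@H](C)Cc1cc(OCc2ccccc2)cc(OCc2ccccc2)c1C(=O)OC(C)(C)C)OC(=O)C[C@@H](OCc3ccccc3)COCc4ccccc4 | intermediate
21 | Criegee adduct of 20: C3 carries hydroxyl and trifluoroacetylperoxy groups (both C3 epimers) | C[C@H](CC(O)(OOC(=O)C(F)(F)F)[C@H](C)Cc1cc(OCc2ccccc2)cc(OCc2ccccc2)c1C(=O)OC(C)(C)C)OC(=O)C[C@@H](OCc3ccccc3)COCc4ccccc4 | intermediate (not isolated)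
22 | tert-butyl 2,4-bis(benzyloxy)-6-[(R)-2-{[(R)-3-{[(R)-3,4-bis(benzyloxy)butanoyl]oxy}butanoyl]oxy}propyl]benzoate | C[C@H](CC(=O)O[C@H](C)Cc1cc(OCc2ccccc2)cc(OCc2ccccc2)c1C(=O)OC(C)(C)C)OC(=O)C[C@@H](OCc3ccccc3)COCc4ccccc4 | intermediate
23 | 2,4-bis(benzyloxy)-6-[(R)-2-{[(R)-3-{[(R)-3,4-bis(benzyloxy)butanoyl]oxy}butanoyl]oxy}propyl]benzoic acid | C[C@H](CC(=O)O[C@H](C)Cc1cc(OCc2ccccc2)cc(OCc2ccccc2)c1C(=O)O)OC(=O)C[C@@H](OCc3ccccc3)COCc4ccccc4 | intermediate
24 | sodium (R)-3-hydroxybutanoate | C[C@@H](O)CC(=O)[O-].[Na+] | starting material
25 | benzyl (R)-3-hydroxybutanoate | C[C@@H](O)CC(=O)OCc1ccccc1 | intermediate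
26 | ion pair of the alkoxytriphenylphosphonium ion of 25 and the carboxylate of 23 | C[C@H](CC(=O)OCc1ccccc1)O[P+](c1ccccc1)(c1ccccc1)c1ccccc1.C[C@H](CC(=O)O[C@H](C)Cc1cc(OCc2ccccc2)cc(OCc2ccccc2)c1C(=O)[O-])OC(=O)C[C@@H](OCc3ccccc3)COCc4ccccc4 | intermediate (not isolated)
27 | (S)-4-(benzyloxy)-4-oxobutan-2-yl 2,4-bis(benzyloxy)-6-[(R)-2-{[(R)-3-{[(R)-3,4-bis(benzyloxy)butanoyl]oxy}butanoyl]oxy}propyl]benzoate | C[C@H](CC(=O)O[C@H](C)Cc1cc(OCc2ccccc2)cc(OCc2ccccc2)c1C(=O)O[C@@H](C)CC(=O)OCc5ccccc5)OC(=O)C[C@@H](OCc3ccccc3)COCc4ccccc4 | intermediate
28 | target | C[C@H](CC(=O)O[C@H](C)Cc1cc(O)cc(O)c1C(=O)O[C@@H](C)CC(=O)O)OC(=O)C[C@@H](O)CO | target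

## Step count and least certain steps

Total step count: 16. Longest linear sequence: 12 steps (steps 1–7, 11, 12, 13, 15 and 16, from 1 and 2).

Step 12 (key step).
- What may go wrong: the peracid adds slowly to a ketone flanked by a branched carbon, and during that time oxidation of the dialkoxybenzene ring or loss of the β-acyloxy group by enolisation and elimination may overtake the insertion. The ring is only partly deactivated by its ester.
- Fallback, from 10 back to 22: the oxygen is inserted at the stage of methyl ketone 10, where only a methyl group competes, nothing can eliminate and the less hindered carbonyl takes up the peracid faster. The same buffered peracid should give tert-butyl 6-[(R)-2-acetoxypropyl]-2,4-bis(benzyloxy)benzoate F1. K2CO3 in methanol at 0 °C should then free tert-butyl 2,4-bis(benzyloxy)-6-[(R)-2-hydroxypropyl]benzoate F2, whose hindered tert-butyl ester is a poor partner for lactonisation. Separately, 19 is coupled (EDC·HCl, DMAP) with commercial tert-butyl (R)-3-hydroxybutanoate F3 to give tert-butyl (R)-3-{[(R)-3,4-bis(benzyloxy)butanoyl]oxy}butanoate F4, which CF3CO2H converts into (R)-3-{[(R)-3,4-bis(benzyloxy)butanoyl]oxy}butanoic acid F5. Carbodiimide esterification of F2 with F5 rejoins the route at 22.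

Step 7.
- What may go wrong: poor facial selectivity. Reagent control by isopinocampheyl ligands is moderate for methyl-ketone enolborinates with a small aldehyde, the α-methyl centre may oppose it, and the C5 epimers may be hard to separate.
- Fallback, from 9 back to 14: lithium di[(E)-prop-1-enyl]cuprate (from (E)-1-bromopropene, t-BuLi and CuI) should convert 9 into tert-butyl 2,4-bis(benzyloxy)-6-[(R,E)-2-methyl-3-oxohex-4-en-1-yl]benzoate F6. Copper-catalysed enantioselective conjugate borylation follows (CuCl, NaOt-Bu, a ferrocenyl bisphosphine of the Josiphos family in the enantiomeric form that delivers boron to the face giving the R centre, B2pin2, MeOH, THF). This gives tert-butyl 2,4-bis(benzyloxy)-6-[(2R,5R)-2-methyl-3-oxo-5-(4,4,5,5-tetramethyl-1,3,2-dioxaborolan-2-yl)hexyl]benzoate F7. NaBO3 oxidises its C–B bond with retention to 14, and the methyl ketone and the aldol reaction are bypassed.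

Step 9.
- What may go wrong: lactonisation of the γ-hydroxy ester under the acid catalyst before the primary hydroxyl is benzylated, and incomplete etherification of the secondary hydroxyl.
- Fallback, from 16 back to 19: the lactone is made on purpose. A trace of TsOH converts 16 into (R)-4-hydroxydihydrofuran-2(3H)-one F8. The same imidate benzylation, now with nothing left to cyclise, gives (R)-4-(benzyloxy)dihydrofuran-2(3H)-one F9. Powdered KOH and BnBr in hot toluene open the lactone to the hydroxy carboxylate and benzylate the primary alkoxide (Williamson ether synthesis on the carboxylate salt, which resists enolisation). Acidification gives 19 directly, so 17 and 18 are bypassed.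

Step 15.
- What may go wrong: β-elimination of the activated β-hydroxy ester to the crotonate in place of substitution, because the carboxylate of the hindered acid is a slow nucleophile.
- Fallback, from 23 back to 27: the ester is formed with retention. 1-Chloro-N,N,2-trimethylprop-1-en-1-amine converts 23 under neutral conditions into 2,4-bis(benzyloxy)-6-[(R)-2-{[(R)-3-{[(R)-3,4-bis(benzyloxy)butanoyl]oxy}butanoyl]oxy}propyl]benzoyl chloride F12. Commercial sodium (S)-3-hydroxybutanoate F10 is benzylated as in step 14 to benzyl (S)-3-hydroxybutanoate F11, which is acylated by F12 with DMAP and Et3N in CH2Cl2 to give 27. The S centre then comes from the chiral pool and no SN2 step is needed.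

## Further compounds

F1 | step 12 | tert-butyl 6-[(R)-2-acetoxypropyl]-2,4-bis(benzyloxy)benzoate | CC(=O)O[C@H](C)Cc1cc(OCc2ccccc2)cc(OCc2ccccc2)c1C(=O)OC(C)(C)C
F2 | step 12 | tert-butyl 2,4-bis(benzyloxy)-6-[(R)-2-hydroxypropyl]benzoate | O[C@H](C)Cc1cc(OCc2ccccc2)cc(OCc2ccccc2)c1C(=O)OC(C)(C)C
F3 | step 12 | tert-butyl (R)-3-hydroxybutanoate | C[C@@H](O)CC(=O)OC(C)(C)C
F4 | step 12 | tert-butyl (R)-3-{[(R)-3,4-bis(benzyloxy)butanoyl]oxy}butanoate | C[C@H](CC(=O)OC(C)(C)C)OC(=O)C[C@@H](OCc1ccccc1)COCc1ccccc1
F5 | step 12 | (R)-3-{[(R)-3,4-bis(benzyloxy)butanoyl]oxy}butanoic acid | C[C@H](CC(=O)O)OC(=O)C[C@@H](OCc1ccccc1)COCc1ccccc1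
F6 | step 7 | tert-butyl 2,4-bis(benzyloxy)-6-[(R,E)-2-methyl-3-oxohex-4-en-1-yl]benzoate | C/C=C/C(=O)[C@H](C)Cc1cc(OCc2ccccc2)cc(OCc2ccccc2)c1C(=O)OC(C)(C)C
F7 | step 7 | tert-butyl 2,4-bis(benzyloxy)-6-[(2R,5R)-2-methyl-3-oxo-5-(4,4,5,5-tetramethyl-1,3,2-dioxaborolan-2-yl)hexyl]benzoate | C[C@H](CC(=O)[C@H](C)Cc1cc(OCc2ccccc2)cc(OCc2ccccc2)c1C(=O)OC(C)(C)C)B1OC(C)(C)C(C)(C)O1
F8 | step 9 | (R)-4-hydroxydihydrofuran-2(3H)-one | O=C1C[C@@H](O)CO1
F9 | step 9 | (R)-4-(benzyloxy)dihydrofuran-2(3H)-one | O=C1C[C@@H](OCc2ccccc2)CO1
F10 | step 15 | sodium (S)-3-hydroxybutanoate | C[C@H](O)CC(=O)[O-].[Na+]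
F11 | step 15 | benzyl (S)-3-hydroxybutanoate | C[C@H](O)CC(=O)OCc1ccccc1
F12 | step 15 | 2,4-bis(benzyloxy)-6-[(R)-2-{[(R)-3-{[(R)-3,4-bis(benzyloxy)butanoyl]oxy}butanoyl]oxy}propyl]benzoyl chloride | C[C@H](CC(=O)O[C@H](C)Cc1cc(OCc2ccccc2)cc(OCc2ccccc2)c1C(Cl)=O)OC(=O)C[C@@H](OCc3ccccc3)COCc4ccccc4
A1 | alternative 1 | tribenzyl derivative of the target with free phenols | C[C@H](CC(=O)O[C@H](C)Cc1cc(O)cc(O)c1C(=O)O[C@@H](C)CC(=O)OCc2ccccc2)OC(=O)C[C@@H](OCc3ccccc3)COCc4ccccc4
A2 | alternative 1 | (S)-4-(benzyloxy)-4-oxobutan-2-yl (R)-5-{[(R)-3-{[(R)-3,4-bis(benzyloxy)butanoyl]oxy}butanoyl]oxy}hex-2-ynoate | C[C@H](CC(=O)O[C@H](C)CC#CC(=O)O[C@@H](C)CC(=O)OCc2ccccc2)OC(=O)C[C@@H](OCc3ccccc3)COCc4ccccc4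
A3 | alternative 1 | 1-methoxy-1,3-bis(trimethylsilyloxy)buta-1,3-diene | COC(O[Si](C)(C)C)=CC(=C)O[Si](C)(C)C
A4 | alternative 2 | (S)-4-(benzyloxy)-4-oxobutan-2-yl 2-{(R)-2-[(tert-butyldimethylsilyl)oxy]propyl}-4,6-dihydroxybenzoate | CC(C)(C)[Si](C)(C)O[C@H](C)Cc1cc(O)cc(O)c1C(=O)O[C@@H](C)CC(=O)OCc2ccccc2
A5 | alternative 2 | 6-{(R)-6-[(tert-butyldimethylsilyl)oxy]-2,4-dioxoheptyl}-2,2-dimethyl-4H-1,3-dioxin-4-one | CC1(C)OC(CC(=O)CC(=O)C[C@@H](C)O[Si](C)(C)C(C)(C)C)=CC(=O)O1
A6 | alternative 2 | benzyl (S)-3-hydroxybutanoate | C[C@H](O)CC(=O)OCc1ccccc1
A7 | alternative 3 | tetrabenzyl derivative of the target with free cap carbinol | C[C@H](CC(=O)O[C@H](C)Cc1cc(OCc2ccccc2)cc(OCc2ccccc2)c1C(=O)O[C@@H](C)CC(=O)OCc3ccccc3)OC(=O)C[C@@H](O)COCc4ccccc4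
A8 | alternative 3 | (S)-4-(benzyloxy)-4-oxobutan-2-yl 2,4-bis(benzyloxy)-6-[(R)-2-{[(R)-3-hydroxybutanoyl]oxy}propyl]benzoate | C[C@@H](O)CC(=O)O[C@H](C)Cc1cc(OCc2ccccc2)cc(OCc2ccccc2)c1C(=O)O[C@@H](C)CC(=O)OCc3ccccc3
A9 | alternative 3 | (R)-benzyl glycidyl ether | C(OCc1ccccc1)[C@H]1CO1
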